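The readings stem from a simulated flask with constants of no real substance; scatter was added.

If partner is lost in pairs beside its reaction with starting material, the quantity to follow is the product made per starting material not made into product.

| flask | starting material | partner | product | time |
|---|---|---|---|---|
| epsilon | 0.250 M | 0.275 M |  |  |
| eta | 0.500 M | 0.275 M |  |  |
| delta | 0.250 M | 0.275 M | 0.120 M |  |
| gamma | 0.250 M | 0.690 M |  | 5.2 h |

- epsilon run (time / h: [product] / M): 0.23: 0.0452; 0.70: 0.1008; 1.3: 0.1143; 2.1: 0.1226; 3.0: 0.1258; 4.1: 0.1271; 5.2: 0.1297
- eta run (time / h: [product] / M): 0.23: 0.0762; 0.70: 0.1486; 1.3: 0.1676; 2.1: 0.1743; 3.0: 0.1771; 4.1: 0.1789; 5.2: 0.1795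
- delta run (time / h: [product] / M): 0.23: 0.1641; 0.70: 0.2181; 1.3: 0.2364; 2.1: 0.2429; 3.0: 0.2469; 4.1: 0.2474; 5.2: 0.2492

(scatter of a reading: 0.001 M)

- Overall: starting material + partner -> product.
- Constant volume, constant temperature.
- "The second partner" is partner.
- An order is taken over about fifteen percent of the charge, up and down.

* the exponent of [starting material] in the starting rate at the charge of the epsilon run (at the point where two percent of the starting material have become product) (one fixed amount of product, the same in the runs compared)
* product in the gamma run at 5.2 h, as a share of the starting material charged

Does product act on the flask? The delta run nets 129 mM by its last reading and the epsilon run makes 0.1297 M, so added product changes little.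

Why do the readings level off? The epsilon run flattens at about half of the starting material charged, although more partner than starting material was charged. Partner therefore seems to go elsewhere.

What law does that loss follow? In my own reckoning, each starting material consumed takes one partner and, with it, a further a[partner]/[starting material] of lost partner, where a is a selectivity factor. For a = 2, integration to zero partner gives a simple rule. Let G be product made over starting material not made into product, and c be partner charged over starting material charged; then G = c.

The epsilon run reads G = 1.08 at c = 1.10, and the eta run reads G = 0.560 at c = 0.550. The return W, which is G divided by c, therefore averages 0.999. The gamma run has c = 2.76, so G = 2.76 and the share G/(1+G) is 73.4 %.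

The forecast differs from this reckoning: it gives 86 % (74 % to 95 %), saying of second-order loss that “it fits the tails poorly”. For the order in starting material it gives 0.85 (0.65 to 1).

The simulation gives an order of 0.60 and a gamma share of 72.7 %.

    starting material + partner → intermediate (9.828 M⁻¹ h⁻¹)
    intermediate → product (7.416 h⁻¹)
    2 starting material → homo dimer (2.588 M⁻¹ h⁻¹)
    2 partner → lost reagent (6.876 M⁻¹ h⁻¹)

At that share the gamma run has G = 2.66, so its return is 0.964. The simulated gamma flask without the step from 2 partner to lost reagent reaches 90.5 %, which is G = 9.55 and a return of 3.46. That step is the main reason for the shortfall, costing the gamma run 18 percentage points.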